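All runs come from a simulation from invented constants, noise included.

At late times the epsilon readings level off, so what I need is the height of that plateau and whether the flask has the catalyst to reach it. Substrate, target and the two isomers form a ring of reversible steps, and the equilibrium of such a ring contains no catalyst amount; the catalyst sets the speed of the approach.

in all of them: substrate 0.20 M; precatalyst 0.11 mol%; impurity 47 µM
- epsilon: the very flask that is asked about, followed so far
- flask: time 40 min

epsilon run (percent of the substrate charged): time / min: target / % = 2.00: 12.2; 4.00: 10.9; 6.00: 11.7; 12.0: 17.5; 25.0: 19.3

(readings scatter by 1 percentage point)

- west: at 40 min add substrate, 50.0% of the amount charged, then wait 20 min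
- east: change nothing and wait 20 min more
- north-west: at 40 min take out 90% of the target then present, then wait 20 min
- south: at 40 min add precatalyst, 100% of the amount charged, then wait 20 min

- target, in percent of the substrate first charged, at 40 min
- the remedy with the largest gain of target, or "none" below 2 percentage points (west / east / north-west / south / none)
- target present, with what was taken out counted in, in percent of the substrate first charged, after east
- target present, with what was taken out counted in, in percent of the substrate first charged, after south

- removed target is counted in
- reactions considered so far: isomer of the product B + free catalyst <-> substrate + free catalyst; substrate <-> target; isomer of the product A + free catalyst <-> isomer of the product B + free catalyst; target <-> isomer of the product A; free catalyst + impurity -> spent catalyst; precatalyst <-> free catalyst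
- additions bring no volume worth counting

I test two inputs before using them. Impurity and loading enter through the spent share s, the impurity charged divided by the catalyst charged (220 µM), since each impurity kills one free catalyst: s = 21.4%. Twice the impurity makes s 42.8% and still leaves 57.2% of the catalyst, so at this s I take neither input as critical, provided the surviving catalyst finishes the approach within 40 min. The plateau reading is different, because its scatter of 1 percentage point passes straight into the answer.

The mean of the last two readings gives 18.4%, and I commit to that for now, east and south. West then gains 9.2 points and north-west 14 points, more than west, so I choose north-west.

The forecast gives 20% now, 20.4% after east and 20.7% after south, a level above mine, and it also picks north-west. Its ground for the catalyst is this: “so the catalyst survives and is not the limit”.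

The flask gives 18.2% now, 18.2% after east and 18.2% after south. The best remedy is north-west, gaining 13 points against 9.1 points for west.

    isomer of the product B + free catalyst ⇌ substrate + free catalyst, rate k1*[free catalyst]*[isomer of the product B] forward; the back reaction follows from the equilibrium constant (k = 40.7 L mol⁻¹ s⁻¹)
    substrate ⇌ target (K = 12.1, k = 0.00186 s⁻¹)
    isomer of the product A + free catalyst ⇌ isomer of the product B + free catalyst, rate k3*[free catalyst]*[isomer of the product A] forward; the back reaction follows from the equilibrium constant (K = 1.36, k = 48.1 L mol⁻¹ s⁻¹)
    target ⇌ isomer of the product A (K = 1.87, k = 0.0113 s⁻¹)
    free catalyst + impurity → spent catalyst (k = 37000 L mol⁻¹ s⁻¹)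
    precatalyst ⇌ free catalyst (K = 3.10, k = 0.00258 s⁻¹)

At 40.0 min the flask holds 21.4% of its catalyst as spent catalyst, where s gave 21.4%. For the neighbour flask with 0.028 mol% of precatalyst, the same reckoning gives s = 83.9%. At 40.0 min that neighbour flask holds 83.9% as spent catalyst, 12.1% as free catalyst and 3.96% as precatalyst. There isomer of the product A, at 41.6%, exceeds isomer of the product B, at 34.8%, and target reads 22.3%.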